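Everything rests on cutting the 7-prenylindole at two bonds together: N1–C2 of its pyrrole ring and the bond from C3 to the central six-membered ring. The feature exploited is that this indole carries the central ring on C3 and only hydrogen on C2. C2 and C3 can therefore be the two carbons of a silyl-capped ethynyl group on an aniline whose other ortho position already holds the prenyl chain (future C7). One palladium-catalysed operation joins a MOM-protected bromohydroquinone, already bearing the N-TIPS-indol-3-yl group, to 2-prenyl-6-(trimethylsilylethynyl)trifluoroacetanilide and closes the pyrrole ring. Fluoride, mild acid and Ag2O then release the dimethoxyquinone.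

Key step: step 12

Remark on the chemistry: the target has no stereocentre and no configured double bond. Slow rotation about the aryl–indole bonds of the protected intermediates is assumed to be without consequence, since the target is defined without axial descriptors.

Step 1
Reactants: 1 bromanil (2,3,5,6-tetrabromocyclohexa-2,5-diene-1,4-dione)
Product: 2 2,5-dibromo-3,6-dimethoxycyclohexa-2,5-diene-1,4-dione
Conditions: NaOMe (2.05 equiv), MeOH, 0 °C to rt
Reagents that add atoms: sodium methoxide, C[O-].[Na+]
Why: Addition–elimination of methoxide on a tetrahaloquinone (vinylogous acyl substitution) should stop at the 2,5-dimethoxy stage, because the first methoxy group feeds one carbonyl and the second methoxide therefore enters at the para-related C–Br carbon, the only one still activated by the unperturbed carbonyl.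

Step 2
Reactants: 2 2,5-dibromo-3,6-dimethoxycyclohexa-2,5-diene-1,4-dione
Product: 3 2,5-dibromo-3,6-dimethoxybenzene-1,4-diol
Conditions: Na2S2O4 (3 equiv), THF/H2O, rt
Reagents that add atoms: none
Why: Dithionite reduction of a quinone to the hydroquinone is fast under two-phase conditions and leaves aryl bromides and methyl ethers untouched.

Step 3
Reactants: 3 2,5-dibromo-3,6-dimethoxybenzene-1,4-diol
Product: 4 1,4-dibromo-2,5-dimethoxy-3,6-bis(methoxymethoxy)benzene
Conditions: MOMCl (3 equiv), iPr2NEt (4 equiv), Bu4NI (cat.), CH2Cl2, 0 °C to reflux, Ar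
Reagents that add atoms: chloromethyl methyl ether, COCCl
Why: Williamson-type O-alkylation of both phenols with the very reactive chloromethyl ether gives formaldehyde acetals that tolerate palladium catalysis, phosphate, carbonate and fluoride and can later be released by mild acid.

Step 4
Reactants: 5 indole
Product: 7 1-(triisopropylsilyl)-1H-indole, via sodium indol-1-ide 6 (not isolated)
Conditions: NaH (1.1 equiv), THF, 0 °C; then iPr3SiCl (1.1 equiv), rt
Reagents that add atoms: chlorotriisopropylsilane, CC(C)[Si](Cl)(C(C)C)C(C)C
Why: N-Silylation of a preformed sodium indolide is routine, and the bulky silyl group masks N–H and screens C2 and C7 for the following borylation.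

Step 5
Reactants: 7 1-(triisopropylsilyl)-1H-indole
Product: 8 3-(4,4,5,5-tetramethyl-1,3,2-dioxaborolan-2-yl)-1-(triisopropylsilyl)-1H-indole
Conditions: [Ir(OMe)(cod)]2 (1.5 mol %), 4,4'-di-tert-butyl-2,2'-bipyridine (3 mol %), B2pin2 (1.0 equiv), hexane, 60 °C
Reagents that add atoms: bis(pinacolato)diboron, CC1(C)OB(OC1(C)C)B1OC(C)(C)C(C)(C)O1
Why: Iridium-catalysed aromatic C–H borylation is governed by sterics, and with N-triisopropylsilyl blocking C2 and C7 the boryl group is known to enter the pyrrole ring at C3.

Step 6
Reactants: 4 1,4-dibromo-2,5-dimethoxy-3,6-bis(methoxymethoxy)benzene (2.5 equiv); 8 3-(4,4,5,5-tetramethyl-1,3,2-dioxaborolan-2-yl)-1-(triisopropylsilyl)-1H-indole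
Product: 9 3-[4-bromo-2,5-dimethoxy-3,6-bis(methoxymethoxy)phenyl]-1-(triisopropylsilyl)-1H-indole
Conditions: Pd(OAc)2 (5 mol %), SPhos (10 mol %), K3PO4 (3 equiv), toluene/H2O 10:1, 90 °C; excess 4 recovered
Reagents that add atoms: none
Why: Suzuki–Miyaura coupling with the SPhos ligand handles bromides flanked by two ortho alkoxy groups, and the excess of the symmetrical, recoverable dibromide 4 keeps the reaction at the mono-arylation stage.

Step 7
Reactants: 10 2-iodoaniline; 11 3-chloro-3-methylbut-1-yne
Product: 12 2-iodo-N-(2-methylbut-3-yn-2-yl)aniline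
Conditions: CuCl (10 mol %), Et3N (1.5 equiv), THF, 0 °C to rt
Reagents that add atoms: none
Why: Copper-catalysed propargylic amination, in which the monovalent copper acetylide of 11 loses chloride to give an allenylidene-type electrophile that the aniline captures at the tertiary carbon, is the standard entry to N-(1,1-dimethylpropargyl)anilines and at room temperature should not touch the C–I bond.

Step 8
Reactants: 12 2-iodo-N-(2-methylbut-3-yn-2-yl)aniline
Product: 13 2-iodo-N-(2-methylbut-3-en-2-yl)aniline
Conditions: H2 (1 atm), Pd/CaCO3 poisoned with Pb(OAc)2, quinoline, EtOAc, rt, stopped after 1 equiv H2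
Reagents that add atoms: none
Why: Lindlar semi-hydrogenation reduces a terminal alkyne much faster than the resulting alkene or an aryl iodide on lead- and quinoline-poisoned palladium, so stopping at one equivalent of hydrogen should give the 1,1-dimethylallylamine with iodine in place.

Step 9
Reactants: 13 2-iodo-N-(2-methylbut-3-en-2-yl)aniline
Product: 14 2-iodo-6-(3-methylbut-2-en-1-yl)aniline
Conditions: pTsOH·H2O (0.5 equiv), MeCN/H2O 10:1, 80 °C
Reagents that add atoms: none
Why: Acid-accelerated aromatic aza-Claisen rearrangement of the N-protonated amine is a suprafacial [3,3] shift that inverts the allyl unit, turning the N-(1,1-dimethylallyl) group into a C-prenyl group at the only free ortho carbon, followed by rearomatisation.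

Step 10
Reactants: 14 2-iodo-6-(3-methylbut-2-en-1-yl)aniline; 15 ethynyl(trimethyl)silane
Product: 16 2-(3-methylbut-2-en-1-yl)-6-[(trimethylsilyl)ethynyl]aniline
Conditions: PdCl2(PPh3)2 (3 mol %), CuI (5 mol %), Et3N, THF, rt to 40 °C
Reagents that add atoms: none
Why: Sonogashira coupling of an aryl iodide proceeds near room temperature, tolerates the free amino group and the prenyl alkene, and installs the two carbons that become C3 and C2 of the new indole.

Step 11
Reactants: 16 2-(3-methylbut-2-en-1-yl)-6-[(trimethylsilyl)ethynyl]aniline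
Product: 17 2,2,2-trifluoro-N-[2-(3-methylbut-2-enyl)-6-(trimethylsilylethynyl)phenyl]acetamide
Conditions: (CF3CO)2O (1.3 equiv), pyridine (2 equiv), CH2Cl2, 0 °C
Reagents that add atoms: trifluoroacetic anhydride, O=C(OC(=O)C(F)(F)F)C(F)(F)F
Why: N-Acylation with the highly electrophilic anhydride overcomes the hindrance of the 2,6-disubstituted aniline, pyridine buffers the acid formed, and the product N–H is acidic enough for carbonate to deprotonate in the key step.

Step 12
Reactants: 9 3-[4-bromo-2,5-dimethoxy-3,6-bis(methoxymethoxy)phenyl]-1-(triisopropylsilyl)-1H-indole; 17 2,2,2-trifluoro-N-[2-(3-methylbut-2-enyl)-6-(trimethylsilylethynyl)phenyl]acetamide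
Product: 19 3-[2,5-dimethoxy-3,6-bis(methoxymethoxy)-4-(1-triisopropylsilylindol-3-yl)phenyl]-7-(3-methylbut-2-enyl)-2-trimethylsilyl-1H-indole, via N-trifluoroacetylindole 18 (not isolated)
Conditions: Pd2(dba)3 (5 mol %), XPhos (20 mol %), K2CO3 (oven-dried, 3 equiv), MeCN, reflux, 17 (1.5 equiv) added over 4 h; then aq NaHCO3, rt
Reagents that add atoms: none
Why: Zerovalent palladium bearing the bulky biarylphosphine inserts into the only C–Br bond of 9, and the divalent arylpalladium bromide so formed binds the alkyne of 17 and makes it electrophilic. The potassium salt of the trifluoroacetamide attacks the silyl-bearing alkyne carbon on the face away from the metal (anti aminopalladation), closing the pyrrole ring in a 5-endo-dig mode through the N1–C2 bond and leaving palladium on the carbon attached to the aniline ring. Reductive elimination from this aryl(indol-3-yl)palladium makes the bond from C3 to the central ring and regenerates zerovalent palladium, and the crowded N-trifluoroacetyl group of 18 is hydrolysed during the bicarbonate quench. The closest known reaction type is the Cacchi synthesis of 3-arylindoles from 2-alkynyltrifluoroacetanilides and aryl bromides, of which a silyl-terminated alkyne is a little-used variant. The step needs the aryl group on C3 and not on C2, which geometry secures because nitrogen can close a five-membered ring only onto the distal alkyne carbon, while the silyl cap removes the terminal C–H through which a Sonogashira-type coupling would lead to a 2-arylindole; dry K2CO3 in an aprotic solvent and slow addition of 17 are chosen to keep that cap on and to keep arylpalladium in excess over free anilide. No stereocentre is created, and the trisubstituted prenyl alkene, the MOM acetals and the N-TIPS group are spectators.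

Step 13
Reactants: 19 3-[2,5-dimethoxy-3,6-bis(methoxymethoxy)-4-(1-triisopropylsilylindol-3-yl)phenyl]-7-(3-methylbut-2-enyl)-2-trimethylsilyl-1H-indole
Product: 20 3-[4-(1H-indol-3-yl)-2,5-dimethoxy-3,6-bis(methoxymethoxy)phenyl]-7-(3-methylbut-2-enyl)-1H-indole
Conditions: Bu4NF (1 M in THF, 5 equiv), THF, rt then 50 °C
Reagents that add atoms: none
Why: Fluoride-induced desilylation cleaves the N–Si bond at once and the C2–Si bond of the 2-silylindole on gentle warming, MOM acetals and the prenyl group being inert to fluoride, and any C2 silyl group that survives would be lost by ipso-protodesilylation in the acidic step that follows.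

Step 14
Reactants: 20 3-[4-(1H-indol-3-yl)-2,5-dimethoxy-3,6-bis(methoxymethoxy)phenyl]-7-(3-methylbut-2-enyl)-1H-indole
Product: 22 2-(1H-indol-3-yl)-3,6-dimethoxy-5-[7-(3-methylbut-2-enyl)-1H-indol-3-yl]cyclohexa-2,5-diene-1,4-dione (CNP0256613.0), via bis-indolyl hydroquinone 21 (not isolated)
Conditions: pTsOH·H2O (0.2 equiv), MeOH/THF 4:1, 40 °C, Ar; then Ag2O (2 equiv), rt
Reagents that add atoms: none
Why: Acid-catalysed acetal exchange with methanol frees the electron-rich hydroquinone under conditions milder than those the prenyl group already survived in step 9, and Ag2O, which also neutralises the acid, then performs the classical two-electron hydroquinone-to-quinone oxidation without touching indoles or alkene.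

Compound list
1 | bromanil (2,3,5,6-tetrabromocyclohexa-2,5-diene-1,4-dione) | O=C1C(Br)=C(Br)C(=O)C(Br)=C1Br | starting material
2 | 2,5-dibromo-3,6-dimethoxycyclohexa-2,5-diene-1,4-dione | COC1=C(Br)C(=O)C(OC)=C(Br)C1=O | intermediate
3 | 2,5-dibromo-3,6-dimethoxybenzene-1,4-diol | COc1c(Br)c(O)c(OC)c(Br)c1O | intermediate
4 | 1,4-dibromo-2,5-dimethoxy-3,6-bis(methoxymethoxy)benzene | COCOc1c(Br)c(OC)c(OCOC)c(Br)c1OC | intermediate
5 | indole | c1ccc2[nH]ccc2c1 | starting material
6 | sodium indol-1-ide (not isolated) | [Na+].c1ccc2[n-]ccc2c1 | intermediate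
7 | 1-(triisopropylsilyl)-1H-indole | CC(C)[Si](C(C)C)(C(C)C)n1ccc2ccccc21 | intermediate
8 | 3-(4,4,5,5-tetramethyl-1,3,2-dioxaborolan-2-yl)-1-(triisopropylsilyl)-1H-indole | CC(C)[Si](C(C)C)(C(C)C)n1cc(B2OC(C)(C)C(C)(C)O2)c2ccccc21 | intermediate
9 | 3-[4-bromo-2,5-dimethoxy-3,6-bis(methoxymethoxy)phenyl]-1-(triisopropylsilyl)-1H-indole | Brc1c(OC)c(OCOC)c(-c2cn([Si](C(C)C)(C(C)C)C(C)C)c3ccccc23)c(OC)c1OCOC | intermediate
10 | 2-iodoaniline | Nc1ccccc1I | starting material
11 | 3-chloro-3-methylbut-1-yne | C#CC(C)(C)Cl | starting material
12 | 2-iodo-N-(2-methylbut-3-yn-2-yl)aniline | C#CC(C)(C)Nc1ccccc1I | intermediate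
13 | 2-iodo-N-(2-methylbut-3-en-2-yl)aniline | C=CC(C)(C)Nc1ccccc1I | intermediate
14 | 2-iodo-6-(3-methylbut-2-en-1-yl)aniline | CC(C)=CCc1cccc(I)c1N | intermediate
15 | ethynyl(trimethyl)silane | C#C[Si](C)(C)C | starting material
16 | 2-(3-methylbut-2-en-1-yl)-6-[(trimethylsilyl)ethynyl]aniline | CC(C)=CCc1cccc(C#C[Si](C)(C)C)c1N | intermediate
17 | 2,2,2-trifluoro-N-[2-(3-methylbut-2-enyl)-6-(trimethylsilylethynyl)phenyl]acetamide | CC(C)=CCc1cccc(C#C[Si](C)(C)C)c1NC(=O)C(F)(F)F | intermediate
18 | 1-(trifluoroacetyl) derivative of 19 (not isolated) | COc1c(-c2c([Si](C)(C)C)n(C(=O)C(F)(F)F)c3c(CC=C(C)C)cccc23)c(OCOC)c(OC)c(-c2cn([Si](C(C)C)(C(C)C)C(C)C)c3ccccc23)c1OCOC | intermediate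
19 | 3-[2,5-dimethoxy-3,6-bis(methoxymethoxy)-4-(1-triisopropylsilylindol-3-yl)phenyl]-7-(3-methylbut-2-enyl)-2-trimethylsilyl-1H-indole | COc1c(-c2c([Si](C)(C)C)[nH]c3c(CC=C(C)C)cccc23)c(OCOC)c(OC)c(-c2cn([Si](C(C)C)(C(C)C)C(C)C)c3ccccc23)c1OCOC | intermediate
20 | 3-[4-(1H-indol-3-yl)-2,5-dimethoxy-3,6-bis(methoxymethoxy)phenyl]-7-(3-methylbut-2-enyl)-1H-indole | COc1c(-c2c[nH]c3c(CC=C(C)C)cccc23)c(OCOC)c(OC)c(-c2c[nH]c3ccccc23)c1OCOC | intermediate
21 | 2-(1H-indol-3-yl)-3,6-dimethoxy-5-[7-(3-methylbut-2-enyl)-1H-indol-3-yl]benzene-1,4-diol (not isolated) | COc1c(-c2c[nH]c3c(CC=C(C)C)cccc23)c(O)c(OC)c(-c2c[nH]c3ccccc23)c1O | intermediate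
22 | 2-(1H-indol-3-yl)-3,6-dimethoxy-5-[7-(3-methylbut-2-enyl)-1H-indol-3-yl]cyclohexa-2,5-diene-1,4-dione (CNP0256613.0) | COC1=C(c2c[nH]c3ccccc23)C(=O)C(OC)=C(c2c[nH]c3c(CC=C(C)C)cccc23)C1=O | target

Total step count: 14.
Longest linear sequence: 8 steps (steps 7 to 14, from 2-iodoaniline 10).

Steps most likely to fail

**Step 12.**
- **Risk:** Oxidative addition to the crowded, electron-rich bromide may be slow. Base-induced loss of the alkyne silyl cap, or metal-free cyclisation of the anilide without aryl transfer, could then outrun the coupling.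
- **Fallback:** It sets out from 9, with 14 and 15 as partners, and rejoins the route at 19. The order of bond formation is inverted by a Larock heteroannulation.
- Bromide 9 is first alkynylated with 15 in a Sonogashira coupling tuned for hindered electron-rich bromides (PdCl2(PhCN)2, P(t-Bu)3, CuI, iPr2NH, dioxane, 40 to 60 °C). The amine base spares the silyl group. This should give 3-[2,5-dimethoxy-3,6-bis(methoxymethoxy)-4-(trimethylsilylethynyl)phenyl]-1-triisopropylsilylindole F1.
- F1 and iodoaniline 14 are then heated with Pd(OAc)2, LiCl and Na2CO3 in DMF at 100 °C. The arylpalladium iodide from 14 adds syn across the alkyne with the silyl-bearing carbon ending next to palladium, and nitrogen then displaces the metal to close the ring, which should deliver 19 directly.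
- The hard oxidative addition is thereby met in a coupling whose partner cannot decompose, and no trifluoroacetanilide is needed.

**Step 6.**
- **Risk:** Coupling may run on at the second bromide, the indolylboronate may protodeboronate in the aqueous base, or transmetalation to the hindered arylpalladium may be sluggish.
- **Fallback:** It sets out from 4 and 7 and rejoins at 9. The polarity of the coupling is reversed, and mono-selectivity is set by stoichiometric metalation.
- Silylindole 7 is iodinated at C3 (N-iodosuccinimide, THF, 0 °C) to 3-iodo-1-(triisopropylsilyl)-1H-indole F2.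
- Dibromide 4 is treated with exactly one equivalent of n-BuLi (THF, −78 °C) to give [4-bromo-2,5-dimethoxy-3,6-bis(methoxymethoxy)phenyl]lithium F3. ZnCl2 converts this into [4-bromo-2,5-dimethoxy-3,6-bis(methoxymethoxy)phenyl]zinc chloride F4.
- Negishi coupling of F4 with F2 (Pd2(dba)3, SPhos, THF, 50 °C) should give 9, because palladium inserts into the unhindered C–I bond far faster than into the flanked C–Br bond.

**Step 8.**
- **Risk:** The C–I bond may be hydrogenolysed on palladium, or reduction may run on to the saturated amine.
- **Fallback:** It sets out from 10 and rejoins at 13. The alkyne stage is bypassed altogether.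
- 2-Methylbut-3-en-2-ol is added to Cl3CCN (DBU cat., CH2Cl2, 0 °C) to give 2-methylbut-3-en-2-yl 2,2,2-trichloroacetimidate F5.
- F5 is combined with 10 under [RhCl(cod)]2 (THF, rt). This is a rhodium-catalysed allylic amination of a tertiary allylic imidate, known to favour the branched N-aryl amine and not expected to activate an aryl iodide at room temperature.

Further compounds
F1 | step 12 | 3-[2,5-dimethoxy-3,6-bis(methoxymethoxy)-4-(trimethylsilylethynyl)phenyl]-1-triisopropylsilylindole | C[Si](C)(C)C#Cc1c(OC)c(OCOC)c(-c2cn([Si](C(C)C)(C(C)C)C(C)C)c3ccccc23)c(OC)c1OCOC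
F2 | step 6 | 3-iodo-1-(triisopropylsilyl)-1H-indole | CC(C)[Si](C(C)C)(C(C)C)n1cc(I)c2ccccc21
F3 | step 6 | [4-bromo-2,5-dimethoxy-3,6-bis(methoxymethoxy)phenyl]lithium | [Li]c1c(OC)c(OCOC)c(Br)c(OC)c1OCOC
F4 | step 6 | [4-bromo-2,5-dimethoxy-3,6-bis(methoxymethoxy)phenyl]zinc chloride | Cl[Zn]c1c(OC)c(OCOC)c(Br)c(OC)c1OCOC
F5 | step 8 | 2-methylbut-3-en-2-yl 2,2,2-trichloroacetimidate | C=CC(C)(C)OC(=N)C(Cl)(Cl)Cl
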